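The twofold-symmetric 3,7-dioxabicyclo[3.3.0]octane hides L-tartaric acid. C2–C1–C5–C6 is its carbon chain and the ring-fusion carbinols C1/C5 are its stereocentres. Everything rests on cutting the oxymethylene–carbinol bonds C4–C5 and C8–C1. In the precursor, the acetonide of bis(chloromethyl) L-tartrate, each carboxyl group holds one CH2Cl over the neighbouring C–H. Two successive enolisations then close both γ-lactone rings in one operation. They form both C–C bonds and both quaternary centres with retention and give a [3.3.3]propellane dilactone that already contains both oxygen rings of the target. The aryl groups are added at the lactone carbons, and the ether rings reclose exo through benzylic cations.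

Key step: step 3

Remark: locants follow the 3,7-dioxabicyclo[3.3.0]octane numbering (C1/C5 ring fusion, C2/C6 benzylic, C4/C8 oxymethylene). TBS = tert-butyldimethylsilyl.

Step 1
Reactants: 1 dimethyl (4R,5R)-2,2-dimethyl-1,3-dioxolane-4,5-dicarboxylate (dimethyl 2,3-O-isopropylidene-L-tartrate)
Product: 2 (4R,5R)-2,2-dimethyl-1,3-dioxolane-4,5-dicarboxylic acid
Conditions: LiOH·H2O (2.3 equiv), THF–H2O, 0 °C to rt; 1 M HCl to pH 2, 0 °C
Reagents that add atoms: lithium hydroxide, [Li+].[OH-]
Why: Ester saponification at low temperature should leave the ketal and both α-alkoxy stereocentres untouched.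

Step 2
Reactants: 2 (4R,5R)-2,2-dimethyl-1,3-dioxolane-4,5-dicarboxylic acid
Product: 3 bis(chloromethyl) (4R,5R)-2,2-dimethyl-1,3-dioxolane-4,5-dicarboxylate
Conditions: ClCH2OSO2Cl (2.5 equiv), NaHCO3 (8 equiv), nBu4NHSO4 (10 mol %), CH2Cl2–H2O, 0 °C to rt
Reagents that add atoms: chloromethyl chlorosulfate, ClCOS(=O)(=O)Cl
Why: Phase-transfer O-alkylation of the carboxylates (SN2) should displace only chlorosulfate, the far better leaving group, so the C–Cl bond is kept and no stereocentre is involved.

Step 3
Reactants: 3 bis(chloromethyl) (4R,5R)-2,2-dimethyl-1,3-dioxolane-4,5-dicarboxylate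
Product: 5 (1R,5R)-1,5-(isopropylidenedioxy)-3,7-dioxabicyclo[3.3.0]octane-2,6-dione ([3.3.3]propellane dilactone), via monolactone chloromethyl ester 4 (not isolated)
Conditions: LiN(iPr)2 (1.05 equiv), THF–DMPU 6:1, 0.01 M, −78 to −50 °C; recool, LiN(iPr)2 (1.10 equiv), −78 to −30 °C
Reagents that add atoms: none
Why: LiN(iPr)2 removes one dioxolane C–H to give the lithium ester enolate, which should survive at −78 °C because the five-membered ring holds the β C–O bond close to the enolate plane, and its carbon displaces chloride from the CH2Cl group of the neighbouring ester (intramolecular SN2 enolate alkylation) to give 4; the second portion of base enolises the new lactone at its ring-fusion C–H and the remaining CH2Cl closes the second lactone in the same way. The closest known reaction types are the alkylation of tartrate acetonide enolates (self-regeneration of stereocentres) and the C-alkylation of enolates with acyloxymethyl halides. Each γ-lactone ring closes in the 5-(enolexo)-exo-tet mode, the neighbouring C–CO2 bond lying almost parallel to the enolate p orbital so that the tether reaches the carbon once the ester adopts its s-cis form. Each new quaternary centre is controlled by the tether: in the trans-diester the carboxyl group stands on the face of the neighbouring C–H, only a cis-fused five-membered ring can form, and CH2 therefore replaces H with retention, while the centre that is still tetrahedral stores the chirality because the base is added in two portions and only one centre is planar at a time. The step needs C- over O-alkylation (O-attack would require a seven-membered ring), cyclisation over intermolecular alkylation (high dilution), and alkylation over β-elimination, ketene formation or proton return (low temperature, irreversible amide base, activated α-acyloxy chloride).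

Step 4
Reactants: 5 [3.3.3]propellane dilactone
Product: 6 (1R,5R)-1,5-(isopropylidenedioxy)-3,7-dioxabicyclo[3.3.0]octane-2,6-diol (bis-lactol, anomer mixture)
Conditions: iBu2AlH (2.3 equiv), CH2Cl2, −78 °C; aq. potassium sodium tartrate
Reagents that add atoms: none
Why: Partial reduction of lactones to lactols should stop at the aluminium hemiacetal, which is stable at −78 °C; the two new anomeric centres are inconsequential.

Step 5
Reactants: 7 4-bromo-2-methoxyphenol
Product: 8 (4-bromo-2-methoxyphenoxy)(tert-butyl)dimethylsilane
Conditions: TBSCl (1.1 equiv), imidazole (1.1 equiv), CH2Cl2, rt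
Reagents that add atoms: tert-butyldimethylsilyl chloride, CC(C)(C)[Si](C)(C)Cl
Why: Standard phenol silylation masks the acidic OH for the organometallic step and can be removed by fluoride at the end.

Step 6
Reactants: 6 bis-lactol; 8 (4-bromo-2-methoxyphenoxy)(tert-butyl)dimethylsilane
Product: 10 (4S,5S)-4,5-bis{(R)-[4-(tert-butyldimethylsilyloxy)-3-methoxyphenyl](hydroxy)methyl}-4,5-bis(hydroxymethyl)-2,2-dimethyl-1,3-dioxolane, via arylmagnesium bromide 9 (not isolated)
Conditions: 8 (6 equiv), Mg, THF, 40 °C; add 6, 0 °C to rt; aqueous work-up
Reagents that add atoms: none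
Why: Grignard addition to the ring-opened hydroxy-aldehyde tautomers of the lactols consumes two equivalents per lactol (one as base), and a Cram chelate of Mg with the aldehyde and dioxolane oxygens should direct the aryl group anti to the quaternary neighbour and favour the (R)-carbinols, although either configuration can be carried on because step 7 ionises these centres.

Step 7
Reactants: 10 tetraol acetonide
Product: 12 (1S,2R,5S,6R)-2,6-bis[4-(tert-butyldimethylsilyloxy)-3-methoxyphenyl]-3,7-dioxabicyclo[3.3.0]octane-1,5-diol, via bis-TBS prinsepiol acetonide 11 (not isolated)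
Conditions: camphorsulfonic acid (20 mol %), CH2Cl2, 0 °C to rt; concentrate; AcOH–H2O–THF 3:1:1, 40 °C
Reagents that add atoms: none
Why: Acid ionises the electron-rich benzylic carbinols and each cis-disposed CH2OH closes a tetrahydrofuran (SN1 cycloetherification, the classical furofuran endgame); the cation should react in the conformer that keeps the C1/C5–O bond in its plane syn to the aryl ring, which places each aryl exo (cis to the ring-fusion oxygen) whatever the carbinol configuration, the trans-locked ketal excludes the 2,5-diaryl ether, and aqueous acetic acid then hydrolyses the ketal.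

Step 8
Reactants: 12 bis-TBS prinsepiol
Product: 13 prinsepiol, (1S,2R,5S,6R)-2,6-bis(4-hydroxy-3-methoxyphenyl)-3,7-dioxabicyclo[3.3.0]octane-1,5-diol
Conditions: nBu4NF (2.2 equiv), AcOH (2.2 equiv), THF, 0 °C
Reagents that add atoms: none
Why: Fluoride cleavage of aryl silyl ethers, buffered so that no phenoxide can open the benzylic ethers through a quinone methide, touches no stereocentre.

Compound list
1 | dimethyl (4R,5R)-2,2-dimethyl-1,3-dioxolane-4,5-dicarboxylate | COC(=O)[C@@H]1OC(C)(C)O[C@H]1C(=O)OC | starting material
2 | (4R,5R)-2,2-dimethyl-1,3-dioxolane-4,5-dicarboxylic acid | OC(=O)[C@@H]1OC(C)(C)O[C@H]1C(=O)O | intermediate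
3 | bis(chloromethyl) (4R,5R)-2,2-dimethyl-1,3-dioxolane-4,5-dicarboxylate | ClCOC(=O)[C@@H]1OC(C)(C)O[C@H]1C(=O)OCCl | intermediate
4 | chloromethyl (3aR,6aR)-2,2-dimethyl-6-oxotetrahydrofuro[3,4-d][1,3]dioxole-3a-carboxylate (monolactone, not isolated) | O=C1OC[C@@]2(C(=O)OCCl)OC(C)(C)O[C@@H]12 | intermediate
5 | (1R,5R)-1,5-(isopropylidenedioxy)-3,7-dioxabicyclo[3.3.0]octane-2,6-dione | O=C1OC[C@]2(OC(C)(C)O3)C(=O)OC[C@]123 | intermediate
6 | (1R,5R)-1,5-(isopropylidenedioxy)-3,7-dioxabicyclo[3.3.0]octane-2,6-diol (anomer mixture) | OC1OC[C@]2(OC(C)(C)O3)C(O)OC[C@]123 | intermediate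
7 | 4-bromo-2-methoxyphenol | COc1cc(Br)ccc1O | starting material
8 | (4-bromo-2-methoxyphenoxy)(tert-butyl)dimethylsilane | COc1cc(Br)ccc1O[Si](C)(C)C(C)(C)C | intermediate
9 | [4-(tert-butyldimethylsilyloxy)-3-methoxyphenyl]magnesium bromide (not isolated) | COc1cc([Mg]Br)ccc1O[Si](C)(C)C(C)(C)C | intermediate
10 | (4S,5S)-4,5-bis{(R)-[4-(tert-butyldimethylsilyloxy)-3-methoxyphenyl](hydroxy)methyl}-4,5-bis(hydroxymethyl)-2,2-dimethyl-1,3-dioxolane | OC[C@]1(OC(C)(C)O[C@@]1(CO)[C@H](O)c2ccc(O[Si](C)(C)C(C)(C)C)c(OC)c2)[C@H](O)c3ccc(O[Si](C)(C)C(C)(C)C)c(OC)c3 | intermediate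
11 | (1S,2R,5S,6R)-2,6-bis[4-(tert-butyldimethylsilyloxy)-3-methoxyphenyl]-1,5-(isopropylidenedioxy)-3,7-dioxabicyclo[3.3.0]octane (not isolated) | COc1cc([C@H]2OC[C@]3(OC(C)(C)O4)[C@@H](c5ccc(O[Si](C)(C)C(C)(C)C)c(OC)c5)OC[C@]234)ccc1O[Si](C)(C)C(C)(C)C | intermediate
12 | (1S,2R,5S,6R)-2,6-bis[4-(tert-butyldimethylsilyloxy)-3-methoxyphenyl]-3,7-dioxabicyclo[3.3.0]octane-1,5-diol | COc1cc([C@H]2OC[C@]3(O)[C@@H](c4ccc(O[Si](C)(C)C(C)(C)C)c(OC)c4)OC[C@]23O)ccc1O[Si](C)(C)C(C)(C)C | intermediate
13 | prinsepiol | COc1cc([C@H]2OC[C@]3(O)[C@@H](c4ccc(O)c(OC)c4)OC[C@]23O)ccc1O | target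

Total step count: 8. Longest linear sequence: 7 (steps 1–4 and 6–8).

Steps most likely to fail

Step 3. Elimination of the dioxolane oxygen, loss of chloromethoxide with ketene formation, or proton return to the enolate may outrun ring closure. Any of these would cost material or erode the configurational memory. The fallback replaces the free lithium enolate by a neutral nucleophile and sets out from 3. In-situ trapping (LiN(iPr)2, Me3SiCl, THF, −100 °C, one equivalent) should give the mono silyl ketene acetal F1. Lewis-acid activation of the chloromethyl ester (ZnBr2, CH2Cl2, Mukaiyama-type alkylation of a silyl ketene acetal with an α-oxygenated chloride) should then close the first lactone to 4, which is now isolated. The same pair of operations on 4, through the lactone silyl ketene acetal F2, comes back to the route at 5.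

Step 7. Reversible ionisation of the benzylic ethers may erode the exo selectivity. The cation may also fragment with loss of formaldehyde (retro-Prins), and a slow ketal hydrolysis may call for acid strong enough to epimerise. The fallback forms the C–O bonds at the primary carbons instead, without any cation, and sets out from 10 (the chelation-controlled diastereomer, purified). Selective sulfonylation of the two primary alcohols (TsCl, pyridine, 0 °C) should give the bis-tosylate F3. NaH in THF should then close both rings by Williamson etherification (5-exo-tet, retention at the carbinol carbons). This comes back to the route at 11, which is isolated and hydrolysed with aqueous acetic acid as in step 7.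

Step 6. The magnesium alkoxide of the ring-opened β-oxido aldehyde may lose formaldehyde by retro-aldol cleavage, or the hindered lactols may open too slowly for clean double addition. The fallback brings in the aryl groups at the lactone oxidation level (C-aryl glycoside protocol) and sets out from 5. The aryllithium F4 (from 8, nBuLi, THF, −78 °C) should add once to each lactone to give the bis-hemiketal F5. Et3SiH with BF3·OEt2 (CH2Cl2, −78 °C) should then reduce the two aryl-stabilised oxocarbenium ions with the rings kept closed, which comes back to the route at 11.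

Further compounds
F1 | step 3 | chloromethyl (R)-5-[(chloromethoxy)(trimethylsilyloxy)methylidene]-2,2-dimethyl-1,3-dioxolane-4-carboxylate | ClCOC(=O)[C@@H]1OC(C)(C)OC1=C(OCCl)O[Si](C)(C)C
F2 | step 3 | trimethylsilyl ketene acetal of monolactone 4 | C[Si](C)(C)OC1=C2OC(C)(C)O[C@]2(C(=O)OCCl)CO1
F3 | step 7 | bis(4-methylbenzenesulfonate) of the two primary alcohols of 10 | Cc1ccc(cc1)S(=O)(=O)OC[C@]2(OC(C)(C)O[C@@]2(COS(=O)(=O)c3ccc(C)cc3)[C@H](O)c4ccc(O[Si](C)(C)C(C)(C)C)c(OC)c4)[C@H](O)c5ccc(O[Si](C)(C)C(C)(C)C)c(OC)c5
F4 | step 6 | [4-(tert-butyldimethylsilyloxy)-3-methoxyphenyl]lithium | [Li]c1ccc(O[Si](C)(C)C(C)(C)C)c(OC)c1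
F5 | step 6 | (1R,5R)-2,6-bis[4-(tert-butyldimethylsilyloxy)-3-methoxyphenyl]-1,5-(isopropylidenedioxy)-3,7-dioxabicyclo[3.3.0]octane-2,6-diol (bis-hemiketal, anomer mixture) | COc1cc(C2(O)OC[C@]3(OC(C)(C)O4)C(O)(c5ccc(O[Si](C)(C)C(C)(C)C)c(OC)c5)OC[C@]234)ccc1O[Si](C)(C)C(C)(C)C
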